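**Plan**

Cuts, in retrosynthetic order: the eight aryl O–benzyl bonds; the ester C–O bond of the C1 carboxyl (cut at the lactate carbon); the ring bond C1–C2; then, in the lactone so revealed, the lactone carbonyl (back to an ortho-allyl group), the alkene–aryl bond and the carbinol C–C bond.
Feature (dihydronaphthalene numbering: C1 = CH–CO2R on fusion carbon C8a, C2 = CH–aryl, C3 = alkene carbon with CO2R, C4 = alkene CH on C4a): the C1–C2 bond lies 1,4 to the C3=C4 alkene and C1 carries a carboxyl, so joining that carboxyl oxygen to C4 gives a six-membered lactone (O, C=O, C1, C8a, C4a, C4: an isochroman-3-one with the alkenyl group on C4), the retron of a [3,3] shift.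
Forward: a 2-allylbenzaldehyde and the propiolate of an (S)-aryllactate are joined by an enantioselective iodo-aldol; Suzuki arylation completes the (Z)-alkene; oxidative cleavage of the allyl group and lactol oxidation close the lactone ring; the ring contraction turns the lactone into the carbocycle; a second lactate is attached and the benzyl groups are removed.
Stereochemistry: both lactate centres come from (S)-methyl glycidate (one kept by O-acylation, one inverted to R by Mitsunobu displacement); the carbinol is set by a chiral oxazaborolidinium catalyst; the Z alkene comes from the iodo-aldol and a stereoretentive coupling; C1 and C2 arise by chirality transfer through an enforced boat transition state.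

Key step: step 10

Remark: the target is taken as drawn, i.e. (1S,2S)-cis ring, (S)-lactate on the C3 ester and (R)-lactate on the C1 ester. Salt forms (phenoxides, carboxylates, magnesium or boron alkoxides awaiting hydrolysis) and catalytic-cycle species carry no number.

**Step 1**
Reactants: 1 2-bromoisovanillin
Product: 2 2-bromo-3,4-dihydroxybenzaldehyde
Conditions: BBr3 (2.5 equiv), CH2Cl2, −78 → 0 °C; aqueous work-up
Reagents that add atoms: none
Why: Lewis-acid aryl methyl ether cleavage (boron complexation, then bromide SN2 attack on the methyl group), to which the aldehyde and the aryl bromide are inert at low temperature.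

**Step 2**
Reactants: 2 2-bromo-3,4-dihydroxybenzaldehyde
Product: 3 3,4-bis(benzyloxy)-2-bromobenzaldehyde
Conditions: BnBr (2.4 equiv), K2CO3, DMF, 60 °C
Reagents that add atoms: benzyl bromide, BrCc1ccccc1
Why: Williamson ether synthesis; both phenoxides are alkylated by SN2 and benzyl is chosen because it can later be removed without hydrogenation.

**Step 3**
Reactants: 3 3,4-bis(benzyloxy)-2-bromobenzaldehyde
Product: 4 2-allyl-3,4-bis(benzyloxy)benzaldehyde
Conditions: allylSnBu3 (1.3 equiv), Pd(PPh3)4 (5 mol%), toluene, 100 °C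
Reagents that add atoms: allyltributylstannane, C=CC[Sn](CCCC)(CCCC)CCCC
Why: Stille cross-coupling; the ortho-formyl group activates the C–Br bond for oxidative addition and the neutral conditions leave the aldehyde and benzyl ethers alone.

**Step 4**
Reactants: 5 4-bromo-1,2-bis(benzyloxy)benzene; 6 methyl (S)-glycidate
Product: 8 methyl (2S)-3-[3,4-bis(benzyloxy)phenyl]-2-hydroxypropanoate, via Grignard reagent 7 (not isolated)
Conditions: Mg, THF, 40 °C; then CuI (10 mol%), 6, THF, −40 → −20 °C; aqueous work-up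
Reagents that add atoms: none
Why: Copper-catalysed Grignard opening of the epoxide at its unsubstituted carbon (SN2), which is faster than addition to the ester at low temperature and does not touch the C2 stereocentre, so (S) is kept.

**Step 5**
Reactants: 8 methyl (2S)-3-[3,4-bis(benzyloxy)phenyl]-2-hydroxypropanoate; 9 propiolic acid
Product: 11 methyl (2S)-3-[3,4-bis(benzyloxy)phenyl]-2-(prop-2-ynoyloxy)propanoate, via O-acylisourea 10 (not isolated)
Conditions: DCC, DMAP (5 mol%), CH2Cl2, −20 → 0 °C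
Reagents that add atoms: none
Why: Steglich esterification; the acid is the activated partner, so the C–O bond at the lactate centre is not broken and (S) is kept, while low temperature and little DMAP limit conjugate addition to the ynoate.

**Step 6**
Reactants: 4 2-allyl-3,4-bis(benzyloxy)benzaldehyde; 11 methyl (2S)-3-[3,4-bis(benzyloxy)phenyl]-2-(prop-2-ynoyloxy)propanoate
Product: 14 (2S)-3-[3,4-bis(benzyloxy)phenyl]-1-methoxy-1-oxopropan-2-yl (2Z)-2-{(S)-[2-allyl-3,4-bis(benzyloxy)phenyl](hydroxy)methyl}-3-iodoprop-2-enoate, via silyl iodoallenolate 12 (not isolated), via trimethylsilyl ether 13 (not isolated)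
Conditions: TMSI (1.5 equiv), chiral oxazaborolidinium triflimide (20 mol%), CH2Cl2, −78 °C; then 1 M HCl, THF, 0 °C
Reagents that add atoms: iodotrimethylsilane, C[Si](C)(C)I
Why: Enantioselective three-component iodo-aldol (β-iodo Morita–Baylis–Hillman-type coupling): TMSI adds iodide 1,4 to the ynoate to give allenolate 12, which attacks the catalyst-bound aldehyde in a Mukaiyama-type aldol anti to iodine, so iodine ends cis to the ester (Z); the catalyst antipode is fixed in a pilot run (Mosher analysis) so that the (S)-carbinol results.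

**Step 7**
Reactants: 14 the (Z)-β-iodo allylic alcohol; 15 3,4-bis(benzyloxy)phenylboronic acid
Product: 16 (2S)-3-[3,4-bis(benzyloxy)phenyl]-1-methoxy-1-oxopropan-2-yl (2Z)-2-{(S)-[2-allyl-3,4-bis(benzyloxy)phenyl](hydroxy)methyl}-3-[3,4-bis(benzyloxy)phenyl]prop-2-enoate
Conditions: Pd(PPh3)4 (5 mol%), K2CO3, THF/H2O, 50 °C
Reagents that add atoms: none
Why: Suzuki–Miyaura coupling of an alkenyl iodide, which keeps the alkene geometry, so the new aryl group stands cis to the ester and trans to the carbinol carbon (Z), as the key step needs.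

**Step 8**
Reactants: 16 the (Z)-β-aryl allylic alcohol
Product: 19 (2S)-3-[3,4-bis(benzyloxy)phenyl]-1-methoxy-1-oxopropan-2-yl (2Z)-3-[3,4-bis(benzyloxy)phenyl]-2-[(1S)-5,6-bis(benzyloxy)-3-hydroxy-3,4-dihydro-1H-isochromen-1-yl]prop-2-enoate (lactol; both anomers), via diol 17 (not isolated), via hydroxy aldehyde 18 (not isolated)
Conditions: OsO4 (2 mol%), NaIO4, 2,6-lutidine, dioxane/H2O, rt
Reagents that add atoms: osmium tetroxide, O=[Os](=O)(=O)=O; sodium periodate, [Na+].[O-]I(=O)(=O)=O
Why: Lemieux–Johnson oxidation; OsO4 dihydroxylates the unhindered monosubstituted allyl alkene far faster than the hindered trisubstituted acrylate alkene, periodate cleaves diol 17, and arylacetaldehyde 18 is trapped at once by the benzylic hydroxyl as the six-membered lactol.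

**Step 9**
Reactants: 19 the lactol
Product: 20 (2S)-3-[3,4-bis(benzyloxy)phenyl]-1-methoxy-1-oxopropan-2-yl (2Z)-3-[3,4-bis(benzyloxy)phenyl]-2-[(1S)-5,6-bis(benzyloxy)-3-oxo-3,4-dihydro-1H-isochromen-1-yl]prop-2-enoate
Conditions: TEMPO (20 mol%), PhI(OAc)2, CH2Cl2, rt
Reagents that add atoms: none
Why: Oxoammonium (TEMPO/PhI(OAc)2) oxidation of a lactol to the lactone under near-neutral conditions, which spare the ionisable benzylic–allylic C–O bond, the Z alkene and the carbinol stereocentre.

**Step 10**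
Reactants: 20 the 1-alkenyl isochroman-3-one
Product: 23 (1S,2S)-7,8-bis(benzyloxy)-2-[3,4-bis(benzyloxy)phenyl]-3-({(2S)-3-[3,4-bis(benzyloxy)phenyl]-1-methoxy-1-oxopropan-2-yl}oxycarbonyl)-1,2-dihydronaphthalene-1-carboxylic acid (1,2-cis), via silyl ketene acetal 21 (not isolated), via trimethylsilyl ester 22 (not isolated)
Conditions: TMSOTf (1.3 equiv), Et3N (3 equiv), toluene, −20 °C → rt (40 °C if needed), Ar; then aq. citric acid, THF
Reagents that add atoms: none
Why: Soft enolisation silylates the benzylic lactone CH2 (the most acidic C–H) to the cyclic silyl ketene acetal 21, which undergoes a concerted [3,3] sigmatropic shift in which C1–C2 forms as the benzylic C–O bond breaks; the closest known reaction type is the Ireland–Claisen ring contraction of 6-alkenyl six-membered lactones. The six-membered carbocycle closes pericyclically, suprafacially on both partners, and because ketene acetal and alkene are tied through the ortho-phenylene unit the array can only adopt a boat (bicyclo[2.2.2]-like) geometry, a chair being sterically impossible. C1 is set by chirality transfer from the (S)-carbinol carbon (future C4): the alkenyl arm can reach the ketene acetal carbon only on the ring face it occupies, which gives (1S) as the C–O stereocentre is consumed. C2 is set by the alkene geometry: in the boat the β-substituent cis to the carbinol carbon points under the fused arene, so the (Z)-alkene places H there and the aryl group outside, which puts aryl cis to the carboxyl, (2S). The step needs enolisation of the lactone CH2 and not the far less acidic lactate C–H, no ionisation of the benzylic–allylic C–O bond (excess amine, non-polar solvent, low temperature) and no epimerisation of the new C1–H (slight excess of silyl triflate only, mild acidic work-up that hydrolyses silyl ester 22).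

**Step 11**
Reactants: 23 the cis C1 acid; 8 methyl (2S)-3-[3,4-bis(benzyloxy)phenyl]-2-hydroxypropanoate
Product: 25 1-{(2R)-3-[3,4-bis(benzyloxy)phenyl]-1-methoxy-1-oxopropan-2-yl} 3-{(2S)-3-[3,4-bis(benzyloxy)phenyl]-1-methoxy-1-oxopropan-2-yl} (1S,2S)-7,8-bis(benzyloxy)-2-[3,4-bis(benzyloxy)phenyl]-1,2-dihydronaphthalene-1,3-dicarboxylate, via alkoxyphosphonium ion 24 (not isolated)
Conditions: 8 (1.3 equiv), PPh3, DIAD, THF, 0 °C → rt
Reagents that add atoms: none
Why: Mitsunobu esterification; the hydroxyl of 8 is activated as alkoxyphosphonium ion 24 and displaced by the carboxylate of 23 in an SN2 step with inversion, which sets the (R) lactate centre, and the acid is never activated at acyl carbon, so the epimerisable C1–H is not put at risk.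

**Step 12**
Reactants: 25 the octabenzyl ether
Product: 26 1-[(2R)-3-(3,4-dihydroxyphenyl)-1-methoxy-1-oxopropan-2-yl] 3-[(2S)-3-(3,4-dihydroxyphenyl)-1-methoxy-1-oxopropan-2-yl] (1S,2S)-2-(3,4-dihydroxyphenyl)-7,8-dihydroxy-1,2-dihydronaphthalene-1,3-dicarboxylate (CNP0237075.1)
Conditions: BCl3 (excess), pentamethylbenzene (excess), CH2Cl2, −78 °C; MeOH quench at −78 °C, Ar
Reagents that add atoms: none
Why: Lewis-acid benzyl ether cleavage with BCl3 at −78 °C, pentamethylbenzene trapping each benzyl cation by Friedel–Crafts alkylation so the catechol rings are not C-benzylated; methyl esters, the acyloxy esters, the alkene and all four stereocentres should be untouched at this temperature.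

**Compound list**

1 | 2-bromoisovanillin (2-bromo-3-hydroxy-4-methoxybenzaldehyde) | O=Cc1ccc(OC)c(O)c1Br | starting material
2 | 2-bromo-3,4-dihydroxybenzaldehyde | O=Cc1ccc(O)c(O)c1Br | intermediate
3 | 3,4-bis(benzyloxy)-2-bromobenzaldehyde | O=Cc1ccc(OCc2ccccc2)c(OCc2ccccc2)c1Br | intermediate
4 | 2-allyl-3,4-bis(benzyloxy)benzaldehyde | O=Cc1ccc(OCc2ccccc2)c(OCc2ccccc2)c1CC=C | intermediate
5 | 4-bromo-1,2-bis(benzyloxy)benzene | Brc1ccc(OCc2ccccc2)c(OCc2ccccc2)c1 | starting material
6 | methyl (S)-glycidate (methyl (2S)-oxirane-2-carboxylate) | COC(=O)[C@@H]1CO1 | starting material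
7 | [3,4-bis(benzyloxy)phenyl]magnesium bromide (Grignard reagent) | Br[Mg]c1ccc(OCc2ccccc2)c(OCc2ccccc2)c1 | intermediate
8 | methyl (2S)-3-[3,4-bis(benzyloxy)phenyl]-2-hydroxypropanoate | COC(=O)[C@@H](O)Cc1ccc(OCc2ccccc2)c(OCc2ccccc2)c1 | intermediate
9 | propiolic acid | C#CC(=O)O | starting material
10 | O-propioloyl-N,N'-dicyclohexylisourea | C#CC(=O)OC(=NC1CCCCC1)NC1CCCCC1 | intermediate
11 | methyl (2S)-3-[3,4-bis(benzyloxy)phenyl]-2-(prop-2-ynoyloxy)propanoate | C#CC(=O)O[C@@H](Cc1ccc(OCc2ccccc2)c(OCc2ccccc2)c1)C(=O)OC | intermediate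
12 | 3-iodoallenyl trimethylsilyl ketene acetal of 11 (silyl iodoallenolate) | IC=C=C(O[Si](C)(C)C)O[C@@H](Cc1ccc(OCc2ccccc2)c(OCc2ccccc2)c1)C(=O)OC | intermediate
13 | trimethylsilyl ether of 14 | C=CCc1c(OCc2ccccc2)c(OCc2ccccc2)ccc1[C@H](O[Si](C)(C)C)/C(C(=O)O[C@@H](Cc1ccc(OCc2ccccc2)c(OCc2ccccc2)c1)C(=O)OC)=C/I | intermediate
14 | (S)-lactate ester of (2Z)-2-{(S)-[2-allyl-3,4-bis(benzyloxy)phenyl](hydroxy)methyl}-3-iodoprop-2-enoic acid | C=CCc1c(OCc2ccccc2)c(OCc2ccccc2)ccc1[C@H](O)/C(C(=O)O[C@@H](Cc1ccc(OCc2ccccc2)c(OCc2ccccc2)c1)C(=O)OC)=C/I | intermediate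
15 | 3,4-bis(benzyloxy)phenylboronic acid | OB(O)c1ccc(OCc2ccccc2)c(OCc2ccccc2)c1 | starting material
16 | (S)-lactate ester of (2Z)-2-{(S)-[2-allyl-3,4-bis(benzyloxy)phenyl](hydroxy)methyl}-3-[3,4-bis(benzyloxy)phenyl]prop-2-enoic acid | C=CCc1c(OCc2ccccc2)c(OCc2ccccc2)ccc1[C@H](O)/C(C(=O)O[C@@H](Cc1ccc(OCc2ccccc2)c(OCc2ccccc2)c1)C(=O)OC)=C/c1ccc(OCc2ccccc2)c(OCc2ccccc2)c1 | intermediate
17 | 2,3-dihydroxypropyl analogue of 16 (diol; epimers at the new carbinol) | OCC(O)Cc1c(OCc2ccccc2)c(OCc2ccccc2)ccc1[C@H](O)/C(C(=O)O[C@@H](Cc1ccc(OCc2ccccc2)c(OCc2ccccc2)c1)C(=O)OC)=C/c1ccc(OCc2ccccc2)c(OCc2ccccc2)c1 | intermediate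
18 | 2-oxoethyl analogue of 16 (hydroxy aldehyde) | O=CCc1c(OCc2ccccc2)c(OCc2ccccc2)ccc1[C@H](O)/C(C(=O)O[C@@H](Cc1ccc(OCc2ccccc2)c(OCc2ccccc2)c1)C(=O)OC)=C/c1ccc(OCc2ccccc2)c(OCc2ccccc2)c1 | intermediate
19 | (S)-lactate ester of (2Z)-3-[3,4-bis(benzyloxy)phenyl]-2-[(1S)-5,6-bis(benzyloxy)-3-hydroxyisochroman-1-yl]prop-2-enoic acid (lactol; anomers) | OC1Cc2c(OCc3ccccc3)c(OCc3ccccc3)ccc2[C@H](O1)/C(C(=O)O[C@@H](Cc2ccc(OCc3ccccc3)c(OCc3ccccc3)c2)C(=O)OC)=C/c1ccc(OCc2ccccc2)c(OCc2ccccc2)c1 | intermediate
20 | (S)-lactate ester of (2Z)-3-[3,4-bis(benzyloxy)phenyl]-2-[(1S)-5,6-bis(benzyloxy)-3-oxoisochroman-1-yl]prop-2-enoic acid (key-step precursor) | O=C1Cc2c(OCc3ccccc3)c(OCc3ccccc3)ccc2[C@H](O1)/C(C(=O)O[C@@H](Cc2ccc(OCc3ccccc3)c(OCc3ccccc3)c2)C(=O)OC)=C/c1ccc(OCc2ccccc2)c(OCc2ccccc2)c1 | intermediate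
21 | 3-(trimethylsilyloxy)-1H-isochromene from 20 (cyclic silyl ketene acetal) | C[Si](C)(C)OC1=Cc2c(OCc3ccccc3)c(OCc3ccccc3)ccc2[C@H](O1)/C(C(=O)O[C@@H](Cc2ccc(OCc3ccccc3)c(OCc3ccccc3)c2)C(=O)OC)=C/c1ccc(OCc2ccccc2)c(OCc2ccccc2)c1 | intermediate
22 | trimethylsilyl ester of 23 | COC(=O)[C@H](Cc1ccc(OCc2ccccc2)c(OCc2ccccc2)c1)OC(=O)C1=Cc2ccc(OCc3ccccc3)c(OCc3ccccc3)c2[C@@H](C(=O)O[Si](C)(C)C)[C@H]1c1ccc(OCc2ccccc2)c(OCc2ccccc2)c1 | intermediate
23 | (1S,2S)-cis C1 acid carrying the C3 (S)-lactate ester (key-step product) | COC(=O)[C@H](Cc1ccc(OCc2ccccc2)c(OCc2ccccc2)c1)OC(=O)C1=Cc2ccc(OCc3ccccc3)c(OCc3ccccc3)c2[C@@H](C(=O)O)[C@H]1c1ccc(OCc2ccccc2)c(OCc2ccccc2)c1 | intermediate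
24 | alkoxyphosphonium ion of 8 | COC(=O)[C@@H](O[P+](c1ccccc1)(c1ccccc1)c1ccccc1)Cc1ccc(OCc2ccccc2)c(OCc2ccccc2)c1 | intermediate
25 | octa-O-benzyl ether of the target (C1 ester (R)-lactate, C3 ester (S)-lactate) | COC(=O)[C@H](Cc1ccc(OCc2ccccc2)c(OCc2ccccc2)c1)OC(=O)C1=Cc2ccc(OCc3ccccc3)c(OCc3ccccc3)c2[C@@H](C(=O)O[C@H](Cc2ccc(OCc3ccccc3)c(OCc3ccccc3)c2)C(=O)OC)[C@H]1c1ccc(OCc2ccccc2)c(OCc2ccccc2)c1 | intermediate
26 | CNP0237075.1 | COC(=O)[C@H](Cc1ccc(O)c(O)c1)OC(=O)C1=Cc2ccc(O)c(O)c2[C@@H](C(=O)O[C@H](Cc2ccc(O)c(O)c2)C(=O)OC)[C@H]1c1ccc(O)c(O)c1 | target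

**Count and risks**

Total: 12 steps. Longest linear sequence: 10 steps (steps 1–3 and 6–12, from 2-bromoisovanillin).

Step 6. The catalyst-bound aldehyde is ortho-substituted and electron-rich, so facial discrimination may be poor or Z selectivity may erode. The Lewis acid may also trigger a carbonyl–ene closure of the ortho-allyl group onto the activated aldehyde. The fallback sets out from 4 and 11 and comes back at 14; it moves stereocontrol from the catalyst to separation. Magnesium iodide in CH2Cl2 at 0 °C adds iodide to 11 to give the magnesium iodoallenolate F1, which adds to 4 in the achiral, Z-selective iodo-aldol. This should give 14 together with its (R)-carbinol epimer F2; because the (S)-lactate is already in place the two are diastereomers, to be separated by preparative HPLC. F2 is recycled: Dess–Martin oxidation gives the iodo enone F3, and Luche reduction (NaBH4, CeCl3, MeOH, −78 °C) returns a mixture of 14 and F2 for a further separation. 14 then enters step 7.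

Step 10. Silylation may take place at the lactate C–H, or the silyl triflate may ionise the benzylic–allylic C–O bond before the shift, with loss of chirality transfer. The amine may also epimerise the new C1–H to the trans acid. The fallback sets out from 19 and comes back at 23; it forms the same C1–C2 bond one oxidation level lower, with no enolisation and no silyl triflate. Lactol 19 is dehydrated (PPTS cat., 4 Å sieves, toluene, 60 °C) to the cyclic enol ether F4, a 1H-isochromene that holds an allyl vinyl ether. Heating (toluene, 110 °C, base-washed glass) should bring about the thermal Claisen ring contraction through the same enforced boat to the cis aldehyde F5. Pinnick oxidation (NaClO2, NaH2PO4, 2-methyl-2-butene, t-BuOH/H2O) then gives 23.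

Step 11. The activated lactate may undergo β-elimination to the cinnamate, the hindered carboxylate may attack too slowly, or the basic betaine may epimerise C1. The fallback sets out from 8 and 23 and comes back at 25; it replaces the redox condensation by displacement on a preformed electrophile. Alcohol 8 is converted with Tf2O and 2,6-lutidine (CH2Cl2, −78 °C) into the triflate F6. The caesium carboxylate of 23 (Cs2CO3, MeCN, −20 → 0 °C) displaces the triflate by SN2 with inversion, which gives 25 with the (R) lactate centre.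

**Further compounds**

F1 | step 6 | magnesium iodoallenolate of 11 | I[Mg]OC(=C=CI)O[C@@H](Cc1ccc(OCc2ccccc2)c(OCc2ccccc2)c1)C(=O)OC
F2 | step 6 | (R)-carbinol epimer of 14 | C=CCc1c(OCc2ccccc2)c(OCc2ccccc2)ccc1[C@@H](O)/C(C(=O)O[C@@H](Cc1ccc(OCc2ccccc2)c(OCc2ccccc2)c1)C(=O)OC)=C/I
F3 | step 6 | (S)-lactate ester of (2Z)-2-[2-allyl-3,4-bis(benzyloxy)benzoyl]-3-iodoprop-2-enoic acid (iodo enone) | C=CCc1c(OCc2ccccc2)c(OCc2ccccc2)ccc1C(=O)/C(C(=O)O[C@@H](Cc1ccc(OCc2ccccc2)c(OCc2ccccc2)c1)C(=O)OC)=C/I
F4 | step 10 | (S)-lactate ester of (2Z)-3-[3,4-bis(benzyloxy)phenyl]-2-[(1S)-5,6-bis(benzyloxy)-1H-isochromen-1-yl]prop-2-enoic acid (cyclic enol ether) | C1=Cc2c(OCc3ccccc3)c(OCc3ccccc3)ccc2[C@H](O1)/C(C(=O)O[C@@H](Cc2ccc(OCc3ccccc3)c(OCc3ccccc3)c2)C(=O)OC)=C/c1ccc(OCc2ccccc2)c(OCc2ccccc2)c1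
F5 | step 10 | (1S,2S)-cis C1 aldehyde carrying the C3 (S)-lactate ester | COC(=O)[C@H](Cc1ccc(OCc2ccccc2)c(OCc2ccccc2)c1)OC(=O)C1=Cc2ccc(OCc3ccccc3)c(OCc3ccccc3)c2[C@@H](C=O)[C@H]1c1ccc(OCc2ccccc2)c(OCc2ccccc2)c1
F6 | step 11 | methyl (2S)-3-[3,4-bis(benzyloxy)phenyl]-2-(trifluoromethanesulfonyloxy)propanoate | COC(=O)[C@@H](OS(=O)(=O)C(F)(F)F)Cc1ccc(OCc2ccccc2)c(OCc2ccccc2)c1
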